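The pyranone ring C is disconnected at O1–C8a and C4–C4a. The route exploits the fact that C8a and C4a are adjacent carbons of ring A, so they can be unveiled together as an aryne, while a 3-hydroxy-2-arylacrylate supplies the whole O1–C2=C3–C4(=O) chain with the ring-B aryl group already on C3. In one fluoride-triggered operation the enolate oxygen and the ester carbon are joined to the aryne and ring C is closed. The aryne precursor is a 2-silylaryl triflate bearing 7-OMe, 6-OBn and a temporary chlorine next to the triflate carbon (future C5), which steers the oxygen to C8a; chlorine and benzyl are then removed by hydrogenolysis.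

Key step: step 7

Remark: 12 is drawn and named as its hydrogen-bonded (Z)-enol; it equilibrates with the aldehyde tautomer, and all forms converge on one enolate under the basic conditions of step 7.

Step 1
Reactants: 1 isovanillin (3-hydroxy-4-methoxybenzaldehyde)
Product: 2 2-chloro-3-hydroxy-4-methoxybenzaldehyde
Conditions: t-BuOCl (1.05 equiv), AcOH, rt
Reagents that add atoms: tert-butyl hypochlorite, CC(C)(C)OCl
Why: Electrophilic aromatic chlorination in which the free phenol directs ortho and chlorine should enter at C2, between OH and CHO, the site that halogenation of isovanillin is known to take.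

Step 2
Reactants: 2 2-chloro-3-hydroxy-4-methoxybenzaldehyde
Product: 3 3-(benzyloxy)-2-chloro-4-methoxybenzaldehyde
Conditions: BnBr, K2CO3, DMF, rt
Reagents that add atoms: benzyl bromide, BrCc1ccccc1
Why: Williamson ether synthesis, the phenoxide displacing bromide from benzyl bromide while the aldehyde and the aryl chloride stay untouched.

Step 3
Reactants: 3 3-(benzyloxy)-2-chloro-4-methoxybenzaldehyde
Product: 5 3-(benzyloxy)-2-chloro-4-methoxyphenol, via 3-(benzyloxy)-2-chloro-4-methoxyphenyl formate 4 (not isolated)
Conditions: mCPBA, CH2Cl2, rt; then K2CO3 (cat.), MeOH, rt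
Reagents that add atoms: meta-chloroperbenzoic acid, O=C(OO)c1cccc(Cl)c1
Why: Baeyer–Villiger (Dakin-type) oxidation in which the electron-rich aryl group, activated by the para methoxy group, migrates to oxygen, and mild methanolysis of the resulting aryl formate releases the phenol.

Step 4
Reactants: 5 3-(benzyloxy)-2-chloro-4-methoxyphenol
Product: 6 3-(benzyloxy)-6-bromo-2-chloro-4-methoxyphenol
Conditions: NBS (1.0 equiv), i-Pr2NH (10 mol%), CH2Cl2, −20 °C to 0 °C
Reagents that add atoms: N-bromosuccinimide, O=C1CCC(=O)N1Br
Why: Electrophilic aromatic bromination directed ortho by the free phenol and para by the benzyloxy group, so C6, the only free position ortho to OH, should be taken in preference to C5.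

Step 5
Reactants: 6 3-(benzyloxy)-6-bromo-2-chloro-4-methoxyphenol
Product: 9 3-(benzyloxy)-2-chloro-4-methoxy-6-(trimethylsilyl)phenyl trifluoromethanesulfonate, via [3-(benzyloxy)-6-bromo-2-chloro-4-methoxyphenoxy]trimethylsilane 7 (not isolated), via lithium 3-(benzyloxy)-2-chloro-4-methoxy-6-(trimethylsilyl)phenolate 8 (not isolated)
Conditions: HMDS, THF, 70 °C, then evaporate; n-BuLi, THF, −100 °C; Tf2O, −100 °C to rt
Reagents that add atoms: hexamethyldisilazane, C[Si](C)(C)N[Si](C)(C)C; trifluoromethanesulfonic anhydride, O=S(=O)(OS(=O)(=O)C(F)(F)F)C(F)(F)F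
Why: Standard one-pot access to 2-silylaryl triflates by O-silylation, bromine–lithium exchange (much faster than any reaction at the C–Cl bond), anionic 1,3 O-to-C silyl shift (retro-Brook rearrangement) and O-triflation of the resulting phenoxide.

Step 6
Reactants: 10 methyl 3,4,5-trimethoxyphenylacetate; 11 methyl formate (excess)
Product: 12 methyl (Z)-3-hydroxy-2-(3,4,5-trimethoxyphenyl)acrylate
Conditions: NaH (1.5 equiv), THF, 0 °C to rt; then aq. HCl
Reagents that add atoms: none
Why: Crossed Claisen condensation (C-formylation) of the only enolisable ester with non-enolisable methyl formate, driven by formation of the stabilised sodium enolate, acidification giving the chelated (Z)-enol with no stereocentre.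

Step 7
Reactants: 9 3-(benzyloxy)-2-chloro-4-methoxy-6-(trimethylsilyl)phenyl trifluoromethanesulfonate (1.0 equiv); 12 methyl (Z)-3-hydroxy-2-(3,4,5-trimethoxyphenyl)acrylate (1.5 equiv)
Product: 14 6-(benzyloxy)-5-chloro-7-methoxy-3-(3,4,5-trimethoxyphenyl)chromen-4-one, via 4-(benzyloxy)-3-chloro-5-methoxybenzyne 13 (not isolated)
Conditions: CsF (4 equiv), THF, 65 °C
Reagents that add atoms: none
Why: Proposed new method: fluoride attacks silicon in 9 and loss of triflate unveils aryne 13, to which the cesium enolate of 12 should add through its formyl-derived oxygen at the aryne carbon remote from chlorine (future C8a), since this places the developing aryl anion at C4a beside the sigma-withdrawing C–Cl bond; that anion then attacks the cis-disposed methyl ester and expels methoxide. The closest known reaction type is the CsF-promoted coupling of arynes with salicylate esters to give xanthones, taken together with the distal nucleophilic addition established for 3-haloarynes. Ring C is closed by a 6-exo-trig acyl substitution (C4–C4a) that follows the intermolecular O1–C8a bond formation. No stereocentre is formed, and only the enolate geometry with oxygen cis to the ester is productive, which the freely interconverting, cesium-chelated contact ion pair in THF should supply. The step needs regioselectivity on an aryne whose 4-benzyloxy and 5-methoxy groups cancel each other, and O- over C-arylation. The temporary chlorine at C5 secures the first, and the fully substituted, aryl-shielded alpha-carbon of the enolate secures the second.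

Step 8
Reactants: 14 6-(benzyloxy)-5-chloro-7-methoxy-3-(3,4,5-trimethoxyphenyl)chromen-4-one
Product: 16 6-hydroxy-7-methoxy-3-(3,4,5-trimethoxyphenyl)chromen-4-one, via 5-chloro-6-hydroxy-7-methoxy-3-(3,4,5-trimethoxyphenyl)chromen-4-one 15 (not isolated)
Conditions: H2 (1 atm), 10% Pd/C, EtOAc–MeOH, rt; then Et3N (2 equiv), H2, rt
Reagents that add atoms: none
Why: Heterogeneous palladium-catalysed hydrogenolysis should first cleave the benzylic C–O bond and, once Et3N is added to take up HCl, the aryl C–Cl bond (hydrodechlorination), while the vinylogous-ester C2=C3 bond of the chromone is reduced much more slowly.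

Compound list
1 | isovanillin (3-hydroxy-4-methoxybenzaldehyde) | COc1ccc(C=O)cc1O | starting material
2 | 2-chloro-3-hydroxy-4-methoxybenzaldehyde | COc1ccc(C=O)c(Cl)c1O | intermediate
3 | 3-(benzyloxy)-2-chloro-4-methoxybenzaldehyde | COc1ccc(C=O)c(Cl)c1OCc1ccccc1 | intermediate
4 | 3-(benzyloxy)-2-chloro-4-methoxyphenyl formate | COc1ccc(OC=O)c(Cl)c1OCc1ccccc1 | intermediate (not isolated)
5 | 3-(benzyloxy)-2-chloro-4-methoxyphenol | COc1ccc(O)c(Cl)c1OCc1ccccc1 | intermediate
6 | 3-(benzyloxy)-6-bromo-2-chloro-4-methoxyphenol | COc1cc(Br)c(O)c(Cl)c1OCc1ccccc1 | intermediate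
7 | [3-(benzyloxy)-6-bromo-2-chloro-4-methoxyphenoxy]trimethylsilane | COc1cc(Br)c(O[Si](C)(C)C)c(Cl)c1OCc1ccccc1 | intermediate (not isolated)
8 | lithium 3-(benzyloxy)-2-chloro-4-methoxy-6-(trimethylsilyl)phenolate | COc1cc([Si](C)(C)C)c([O-])c(Cl)c1OCc1ccccc1.[Li+] | intermediate (not isolated)
9 | 3-(benzyloxy)-2-chloro-4-methoxy-6-(trimethylsilyl)phenyl trifluoromethanesulfonate | COc1cc([Si](C)(C)C)c(OS(=O)(=O)C(F)(F)F)c(Cl)c1OCc1ccccc1 | intermediate
10 | methyl 3,4,5-trimethoxyphenylacetate | COC(=O)Cc1cc(OC)c(OC)c(OC)c1 | starting material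
11 | methyl formate | COC=O | starting material
12 | methyl (Z)-3-hydroxy-2-(3,4,5-trimethoxyphenyl)acrylate | COC(=O)/C(=C\O)c1cc(OC)c(OC)c(OC)c1 | intermediate
13 | 4-(benzyloxy)-3-chloro-5-methoxybenzyne (1,2-didehydrobenzene numbering) | COC1=CC#CC(Cl)=C1OCc1ccccc1 | intermediate (not isolated)
14 | 6-(benzyloxy)-5-chloro-7-methoxy-3-(3,4,5-trimethoxyphenyl)chromen-4-one | COc1cc2occ(-c3cc(OC)c(OC)c(OC)c3)c(=O)c2c(Cl)c1OCc1ccccc1 | intermediate
15 | 5-chloro-6-hydroxy-7-methoxy-3-(3,4,5-trimethoxyphenyl)chromen-4-one | COc1cc2occ(-c3cc(OC)c(OC)c(OC)c3)c(=O)c2c(Cl)c1O | intermediate (not isolated)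
16 | 6-hydroxy-7-methoxy-3-(3,4,5-trimethoxyphenyl)chromen-4-one | COc1cc2occ(-c3cc(OC)c(OC)c(OC)c3)c(=O)c2cc1O | target

Total step count: 8. Longest linear sequence: 7 steps (steps 1, 2, 3, 4, 5, 7, 8); step 6 is a one-step branch.

Steps most likely to fail

Step 7 (proposed new method). The enolate may react through carbon, leading to acyl-alkylation via the formyl group. It may also add from the geometry with oxygen trans to the ester, so that the aryl anion is only protonated. Finally, the aryl anion may expel the neighbouring chloride before it acylates. The fallback uses known chemistry, sets out from 10 and comes back to the route at target 16. Saponification of 10 (LiOH, THF–H2O) would give 3,4,5-trimethoxyphenylacetic acid F1. Friedel–Crafts acylation of purchased 2-methoxyhydroquinone F2 with F1 in BF3·OEt2 at 80 °C should occur at the ring position ortho to one hydroxyl and para to the methoxy group. It would give the deoxybenzoin 1-(2,5-dihydroxy-4-methoxyphenyl)-2-(3,4,5-trimethoxyphenyl)ethan-1-one F3. Treatment of F3 with DMF and MsCl in BF3·OEt2 at 70 °C (one-carbon insertion at the methylene and cyclisation) should give 16 directly, with no chlorine or benzyl group to remove.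

Step 8. Hydrodechlorination at the hindered peri position may stall, or prolonged exposure may saturate the C2=C3 bond. The fallback separates the two cleavages into non-hydrogenative operations, sets out from 14 and comes back at 16. Homogeneous palladium-catalysed formate reduction of the aryl chloride (Pd(OAc)2, XPhos, HCO2Na, DMF, 80 °C) leaves the benzyl ether and the enone alone. It would give 6-(benzyloxy)-7-methoxy-3-(3,4,5-trimethoxyphenyl)chromen-4-one F4. Lewis-acid debenzylation with BCl3 and pentamethylbenzene in CH2Cl2 at −78 °C would then give 16.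

Step 4. Bromination may go to the position next to the methoxy group, or the electron-rich hydroquinone monoether may be oxidised to a quinone. The fallback replaces electrophilic halogenation by directed ortho-metalation, sets out from 5 and comes back at 9, bypassing steps 4 and 5.
- Carbamoylation of 5 (isopropyl isocyanate, Et3N, CH2Cl2) would give 3-(benzyloxy)-2-chloro-4-methoxyphenyl isopropylcarbamate F5.
- N-Silylation in the flask (TBSOTf, TMEDA, Et2O) would give 3-(benzyloxy)-2-chloro-4-methoxyphenyl N-(tert-butyldimethylsilyl)-N-isopropylcarbamate F6.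
- Lithiation (n-BuLi, TMEDA, −78 °C) at C6, the only free position ortho to the carbamate, and a TMSCl quench would give 3-(benzyloxy)-2-chloro-4-methoxy-6-(trimethylsilyl)phenyl N-(tert-butyldimethylsilyl)-N-isopropylcarbamate F7.
- Acidic work-up would give 3-(benzyloxy)-2-chloro-4-methoxy-6-(trimethylsilyl)phenyl isopropylcarbamate F8.
- One-pot carbamate cleavage and triflation (DBU, Et2NH, MeCN, 40 °C; then PhNTf2) would give 9.

Further compounds
F1 | step 7 | 3,4,5-trimethoxyphenylacetic acid | OC(=O)Cc1cc(OC)c(OC)c(OC)c1
F2 | step 7 | 2-methoxyhydroquinone (purchased) | COc1cc(O)ccc1O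
F3 | step 7 | 1-(2,5-dihydroxy-4-methoxyphenyl)-2-(3,4,5-trimethoxyphenyl)ethan-1-one | COc1cc(O)c(C(=O)Cc2cc(OC)c(OC)c(OC)c2)cc1O
F4 | step 8 | 6-(benzyloxy)-7-methoxy-3-(3,4,5-trimethoxyphenyl)chromen-4-one | COc1cc2occ(-c3cc(OC)c(OC)c(OC)c3)c(=O)c2cc1OCc1ccccc1
F5 | step 4 | 3-(benzyloxy)-2-chloro-4-methoxyphenyl isopropylcarbamate | COc1ccc(OC(=O)NC(C)C)c(Cl)c1OCc1ccccc1
F6 | step 4 | 3-(benzyloxy)-2-chloro-4-methoxyphenyl N-(tert-butyldimethylsilyl)-N-isopropylcarbamate | COc1ccc(OC(=O)N(C(C)C)[Si](C)(C)C(C)(C)C)c(Cl)c1OCc1ccccc1
F7 | step 4 | 3-(benzyloxy)-2-chloro-4-methoxy-6-(trimethylsilyl)phenyl N-(tert-butyldimethylsilyl)-N-isopropylcarbamate | COc1cc([Si](C)(C)C)c(OC(=O)N(C(C)C)[Si](C)(C)C(C)(C)C)c(Cl)c1OCc1ccccc1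
F8 | step 4 | 3-(benzyloxy)-2-chloro-4-methoxy-6-(trimethylsilyl)phenyl isopropylcarbamate | COc1cc([Si](C)(C)C)c(OC(=O)NC(C)C)c(Cl)c1OCc1ccccc1
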